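**Plan**
Cuts, in retrosynthetic order: the gallate ester bond at O3, C4–C4a of ring C, the aryl ether bond C2–O1, the epoxide oxygen on C3/C4, and C2–C3.
Enabling feature: C4 carries only hydrogens and lies between the oxygenated C3 and ring-A carbon C4a. With ring C opened, ring A is a 1,3,5-trioxygenated benzene whose two carbons flanking the O1-bearing carbon are identical, so ring A can open a C3–C4 terminal epoxide at C4 with only one possible outcome.
Forward order: rings A, B and the galloyl ring are bought. Vinyl addition joins C2–C3, epoxidation oxygenates C3/C4, etherification joins O1 to C2, and ring C (the only ring built) closes. Acylation at O3 and global debenzylation finish the route.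
Stereochemistry: one tartrate-controlled kinetic-resolution epoxidation selects the C2 carbinol enantiomer and creates C3 as R (erythro pair). SN2 inversion in the etherification turns C2 from S into R, which gives the 2,3-cis relation. No later step breaks a bond at C2 or C3.

Key step: step 4

Assumption: 3,5-bis(benzyloxy)phenol and 3,4,5-tris(benzyloxy)benzoic acid are treated as catalogue compounds, and flavan numbering (O1, C2, C3, C4, C4a, C8a) is also applied to the open-chain intermediates.

**Step 1**
Reactants: 1 4-(benzyloxy)benzaldehyde; 2 vinylmagnesium bromide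
Product: 3 rac-1-[4-(benzyloxy)phenyl]prop-2-en-1-ol
Conditions: 2 (1.1 equiv, 1 M in THF), THF, -78 °C to 0 °C; sat. aq. NH4Cl
Reagents that add atoms: vinylmagnesium bromide (2), C=C[Mg]Br
Why: Grignard 1,2-addition to a non-enolisable aromatic aldehyde should form the C2–C3 bond without touching the benzyl ether, and the new carbinol centre (future C2) is left racemic on purpose because step 2 sorts the enantiomers.

**Step 2**
Reactants: 3 rac-1-[4-(benzyloxy)phenyl]prop-2-en-1-ol
Product: 4 (S)-[4-(benzyloxy)phenyl][(R)-oxiran-2-yl]methanol (erythro, anti epoxy alcohol)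
Conditions: Ti(OiPr)4 (0.15 equiv), L-(+)-DIPT (0.20 equiv), t-BuOOH (0.45 equiv, anhydrous in toluene), 4 Å MS, CH2Cl2, -20 °C
Reagents that add atoms: tert-butyl hydroperoxide, CC(C)(C)OO
Why: In this Sharpless kinetic resolution (titanium–tartrate epoxidation of a racemic secondary allylic alcohol) with L-(+)-DIPT, the (R)-enantiomer of 3 is the fast-reacting one and takes up oxygen on the alkene face leading to the erythro epoxy alcohol, so with less than half an equivalent of oxidant C2 is fixed by selection (its descriptor changes from R to S only because vinyl becomes oxiranyl) and C3 is created as R under matched reagent and substrate control, while the (S)-enantiomer of 3 stays unreacted and is removed by chromatography.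

**Step 3**
Reactants: 4 (S)-[4-(benzyloxy)phenyl][(R)-oxiran-2-yl]methanol; 5 3,5-bis(benzyloxy)phenol
Product: 6 (R)-2-[(R)-[3,5-bis(benzyloxy)phenoxy][4-(benzyloxy)phenyl]methyl]oxirane
Conditions: PPh3 (1.5 equiv), DIAD (1.5 equiv), toluene, 0 °C to rt
Reagents that add atoms: 3,5-bis(benzyloxy)phenol (5), Oc1cc(OCc2ccccc2)cc(OCc2ccccc2)c1
Why: In this Mitsunobu etherification the phenoxide of 5 should displace the alkoxyphosphonium group by SN2 with inversion, turning C2 from S into R without touching the C3–O bond or the oxirane; the electron-withdrawing oxirane next to C2, the non-polar solvent and the low temperature hold back ionisation of the 4-benzyloxybenzylic centre, and because C3 is fixed any leakage would show up as a separable diastereomer and not as loss of enantiopurity.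

**Step 4**
Reactants: 6 (R)-2-[(R)-[3,5-bis(benzyloxy)phenoxy][4-(benzyloxy)phenyl]methyl]oxirane
Product: 7 (2R,3R)-5,7-bis(benzyloxy)-2-[4-(benzyloxy)phenyl]chroman-3-ol (5,7,4'-tri-O-benzyl-epiafzelechin)
Conditions: AuCl3 (5 mol %), AgOTf (15 mol %), 4 Å MS, ClCH2CH2Cl (0.01 M), 0 °C to rt
Reagents that add atoms: none
Why: Cationic trivalent gold formed from AuCl3 and AgOTf binds the epoxide oxygen and polarises the C4–O bond; the ring-A carbon ortho to O1, which is ortho or para to all three ether oxygens, attacks C4 from the rear, and loss of the arenium proton followed by protonolysis of the gold alkoxide releases the C3 hydroxyl and the catalyst. The closest known reaction type is the Lewis-acid- or gold-catalysed intramolecular Friedel–Crafts cycloalkylation of aryl glycidyl ethers to chroman-3-ols. Ring C closes in the 6-endo-tet mode, with C4–C4a as the only new skeletal bond. No stereocentre is created: the C3–O bond is never broken, so C3 stays R, and C2 is a spectator that stays R as long as C2–O1 does not ionise. Attack at C4 rather than C3 is secured by the unhindered primary terminus, by the inductive destabilisation of positive charge at C3 next to the aryloxy-bearing C2 and by the poor rear-side alignment available for the 5-exo dihydrobenzofuran closure; no ortho/ortho choice arises because ring A is symmetric about the O1–C8a axis, and the para carbon cannot reach. Epoxide activation must also outrun heterolysis of the 4-benzyloxybenzylic C2–O1 bond and intermolecular alkylation, which is addressed by low catalyst loading, low temperature, exclusion of water (no free TfOH) and high dilution.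

**Step 5**
Reactants: 7 (2R,3R)-5,7-bis(benzyloxy)-2-[4-(benzyloxy)phenyl]chroman-3-ol; 8 3,4,5-tris(benzyloxy)benzoic acid
Product: 9 (2R,3R)-5,7-bis(benzyloxy)-2-[4-(benzyloxy)phenyl]chroman-3-yl 3,4,5-tris(benzyloxy)benzoate
Conditions: DCC (1.5 equiv), DMAP (0.2 equiv), CH2Cl2, 0 °C to rt
Reagents that add atoms: 3,4,5-tris(benzyloxy)benzoic acid (8), OC(=O)c1cc(OCc2ccccc2)c(OCc2ccccc2)c(OCc2ccccc2)c1
Why: In this Steglich esterification DMAP relays the O-acylisourea of 8 as an acylpyridinium ion to the hindered C3 hydroxyl, the only free OH in 7, and the configuration is kept because the C3–O bond is not broken.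

**Step 6**
Reactants: 9 (2R,3R)-5,7-bis(benzyloxy)-2-[4-(benzyloxy)phenyl]chroman-3-yl 3,4,5-tris(benzyloxy)benzoate
Product: 10 (2R,3R)-5,7-dihydroxy-2-(4-hydroxyphenyl)chroman-3-yl 3,4,5-trihydroxybenzoate (epiafzelechin 3-O-gallate)
Conditions: H2 (1 atm), Pd(OH)2/C, THF/MeOH, rt, work-up under argon
Reagents that add atoms: none
Why: Catalytic hydrogenolysis should cleave all six O-benzyl bonds in one neutral operation that leaves the gallate ester and both stereocentres untouched, and since the secondary, ring-bound C2–O1 bond reacts much more slowly than primary benzyl ethers, stopping at full debenzylation should deliver 10.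

**Compound list**
1 | 4-(benzyloxy)benzaldehyde | O=Cc1ccc(OCc2ccccc2)cc1 | starting material
2 | vinylmagnesium bromide | C=C[Mg]Br | starting material
3 | rac-1-[4-(benzyloxy)phenyl]prop-2-en-1-ol | C=CC(O)c1ccc(OCc2ccccc2)cc1 | intermediate
4 | (S)-[4-(benzyloxy)phenyl][(R)-oxiran-2-yl]methanol | O[C@H]([C@H]1CO1)c1ccc(OCc2ccccc2)cc1 | intermediate
5 | 3,5-bis(benzyloxy)phenol | Oc1cc(OCc2ccccc2)cc(OCc2ccccc2)c1 | starting material
6 | (R)-2-[(R)-[3,5-bis(benzyloxy)phenoxy][4-(benzyloxy)phenyl]methyl]oxirane | C(Oc1cc(OCc2ccccc2)cc(O[C@@H]([C@H]2CO2)c2ccc(OCc3ccccc3)cc2)c1)c1ccccc1 | intermediate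
7 | (2R,3R)-5,7-bis(benzyloxy)-2-[4-(benzyloxy)phenyl]chroman-3-ol | O[C@@H]1Cc2c(OCc3ccccc3)cc(OCc3ccccc3)cc2O[C@@H]1c1ccc(OCc2ccccc2)cc1 | intermediate
8 | 3,4,5-tris(benzyloxy)benzoic acid | OC(=O)c1cc(OCc2ccccc2)c(OCc2ccccc2)c(OCc2ccccc2)c1 | starting material
9 | (2R,3R)-5,7-bis(benzyloxy)-2-[4-(benzyloxy)phenyl]chroman-3-yl 3,4,5-tris(benzyloxy)benzoate | O=C(O[C@@H]1Cc2c(OCc3ccccc3)cc(OCc3ccccc3)cc2O[C@@H]1c1ccc(OCc2ccccc2)cc1)c1cc(OCc2ccccc2)c(OCc2ccccc2)c(OCc2ccccc2)c1 | intermediate
10 | (2R,3R)-5,7-dihydroxy-2-(4-hydroxyphenyl)chroman-3-yl 3,4,5-trihydroxybenzoate | O=C(O[C@@H]1Cc2c(O)cc(O)cc2O[C@@H]1c1ccc(O)cc1)c1cc(O)c(O)c(O)c1 | target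

Total step count: 6. Longest linear sequence: 6 steps (1 to 10).

**Steps most likely to fail**

**Step 4.** Heterolysis of the C2–O1 bond (loss of the phenol, scrambling at C2), opening at C3, or intermolecular alkylation of the electron-rich ring may outrun ring closure.

The fallback sets out from 5 and 4 and returns at 7. It forms the same C4–C4a bond with ring A acting as an aryl-lithium under base instead of a π-nucleophile under acid, so no acid ever meets the C2–O1 bond.
- Iodination of 5 ortho to the hydroxyl (NIS, CH2Cl2, -20 °C) gives 3,5-bis(benzyloxy)-2-iodophenol F1.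
- Mitsunobu coupling of F1 with 4 under the conditions of step 3 gives the iodinated epoxy ether F2.
- LiBr and AcOH in THF open the oxirane at C4 to the bromohydrin F3.
- TBSCl and imidazole in DMF give the silyl ether F4.
- n-BuLi in THF at -78 °C effects iodine–lithium exchange, and the aryl-lithium displaces the primary bromide (Parham cyclialkylation, 6-exo-tet) to give the 3-O-TBS flavan F5.
- TBAF in THF frees 7.

**Step 3.** Partial ionisation of the alkoxyphosphonium salt at the 4-benzyloxybenzylic carbon (loss of inversion fidelity at C2), C-alkylation of the phenol, or phenoxide attack on the oxirane may compete.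

The fallback sets out from 2 and 5 and returns at 7. The donor on ring B is replaced by an acceptor for as long as C2 is a reactive centre.
- Bought 4-formylphenyl pivalate F6 takes the place of 1, and addition of 2 at -78 °C gives the racemic allylic alcohol F7.
- The L-(+)-DIPT kinetic resolution of step 2 gives the epoxy alcohol F8.
- Mitsunobu coupling with 5 gives the pivaloyloxy epoxy ether F9. Neither its phosphonium precursor nor its C2–O1 bond is prone to ionise.
- The gold-catalysed closure of step 4 gives the pivaloyloxy chromanol F10.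
- NaOMe in MeOH/THF at 0 °C removes the pivalate to give the 4'-phenol F11.
- BnBr and K2CO3 in acetone benzylate only the phenol and give 7.

**Step 2.** Sluggish epoxidation of the monosubstituted alkene, too small a rate difference between the enantiomers at the chosen conversion, titanium-promoted ionisation of the allylic alcohol, or isopropoxide opening of the terminal epoxide may occur.

The fallback sets out from 3 and returns at 4. Enantiomer selection is separated from epoxidation.
- Acylation with Candida antarctica lipase B and vinyl acetate in toluene at 30 °C converts only the (R)-alcohol into the (R)-allylic acetate F12.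
- After separation, K2CO3 in MeOH at 0 °C gives the (R)-allylic alcohol F13.
- F13 is epoxidised to completion in the matched sense (Ti(OiPr)4, L-(+)-DIPT, t-BuOOH 1.5 equiv, 4 Å MS, CH2Cl2, -20 °C) to give 4.

**Further compounds**
F1 | step 4 | 3,5-bis(benzyloxy)-2-iodophenol | Oc1cc(OCc2ccccc2)cc(OCc2ccccc2)c1I
F2 | step 4 | (R)-2-[(R)-[3,5-bis(benzyloxy)-2-iodophenoxy][4-(benzyloxy)phenyl]methyl]oxirane | Ic1c(OCc2ccccc2)cc(OCc2ccccc2)cc1O[C@@H]([C@H]1CO1)c1ccc(OCc2ccccc2)cc1
F3 | step 4 | (1R,2S)-1-[3,5-bis(benzyloxy)-2-iodophenoxy]-1-[4-(benzyloxy)phenyl]-3-bromopropan-2-ol | Ic1c(OCc2ccccc2)cc(OCc2ccccc2)cc1O[C@@H]([C@H](O)CBr)c1ccc(OCc2ccccc2)cc1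
F4 | step 4 | tert-butyldimethylsilyl ether of F3 | Ic1c(OCc2ccccc2)cc(OCc2ccccc2)cc1O[C@@H]([C@H](O[Si](C)(C)C(C)(C)C)CBr)c1ccc(OCc2ccccc2)cc1
F5 | step 4 | (2R,3R)-5,7-bis(benzyloxy)-2-[4-(benzyloxy)phenyl]-3-(tert-butyldimethylsilyloxy)chroman | CC(C)(C)[Si](C)(C)O[C@@H]1Cc2c(OCc3ccccc3)cc(OCc3ccccc3)cc2O[C@@H]1c1ccc(OCc2ccccc2)cc1
F6 | step 3 | 4-formylphenyl pivalate (bought) | CC(C)(C)C(=O)Oc1ccc(C=O)cc1
F7 | step 3 | rac-4-(1-hydroxyprop-2-en-1-yl)phenyl pivalate | C=CC(O)c1ccc(OC(=O)C(C)(C)C)cc1
F8 | step 3 | 4-[(S)-hydroxy[(R)-oxiran-2-yl]methyl]phenyl pivalate | O[C@H]([C@H]1CO1)c1ccc(OC(=O)C(C)(C)C)cc1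
F9 | step 3 | 4-[(R)-[3,5-bis(benzyloxy)phenoxy][(R)-oxiran-2-yl]methyl]phenyl pivalate | c1ccccc1COc1cc(OCc2ccccc2)cc(O[C@@H]([C@H]2CO2)c2ccc(OC(=O)C(C)(C)C)cc2)c1
F10 | step 3 | 4-[(2R,3R)-5,7-bis(benzyloxy)-3-hydroxychroman-2-yl]phenyl pivalate | O[C@@H]1Cc2c(OCc3ccccc3)cc(OCc3ccccc3)cc2O[C@@H]1c1ccc(OC(=O)C(C)(C)C)cc1
F11 | step 3 | (2R,3R)-5,7-bis(benzyloxy)-2-(4-hydroxyphenyl)chroman-3-ol | O[C@@H]1Cc2c(OCc3ccccc3)cc(OCc3ccccc3)cc2O[C@@H]1c1ccc(O)cc1
F12 | step 2 | (R)-1-[4-(benzyloxy)phenyl]prop-2-en-1-yl acetate | C=C[C@@H](OC(C)=O)c1ccc(OCc2ccccc2)cc1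
F13 | step 2 | (R)-1-[4-(benzyloxy)phenyl]prop-2-en-1-ol | C=C[C@@H](O)c1ccc(OCc2ccccc2)cc1
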